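**Plan**

- Retrosynthesis: the B-ring benzyl ether is removed last. Before that, ring A is cut at C8–C8a and C4a–C5 (a sulfinyl group restored at C4a, methanol at C5), giving the ring-C sulfinyl dihydropyranone 14 and the tetraoxygenated diene 18.
- Enabling feature: ring A (C4a, C5, C6, C7, C8, C8a) with 5-OH, 6-OMe, 7-OH and 8-H is the aromatised [4+2] adduct of a 1,2,3-trioxygenated butadiene (C5–C8) with the C4a=C8a enone bond of ring C.
- Ring C is cut at O1–C8a and C4a–C8a (a one-carbon unit) and at C4–C4a, giving Weinreb amide 10 and methyl phenyl sulfoxide. Amide 10 is cut at C2–C3 to the arylacetyl imide 8 and formaldehyde.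
- Forward order: B-ring arylacetic acid, Evans imide, C3 hydroxymethylation, β-ketosulfoxide chain, ring C, ring A by cycloaddition–aromatisation, debenzylation.
- Stereochemistry: the only centre, C3 (R), comes from (S)-4-benzyl-2-oxazolidinone in the titanium-enolate hydroxymethylation and is carried through under conditions that avoid base at C3–H.

Key step: step 12

Remark: chromanone numbering (O1, C2, C3, C4, C4a, C5–C8, C8a) is used for the future atoms of all intermediates; metal enolates and lithiated carbanions formed in situ are treated as reactive forms of their numbered parents; the sulfoxide is used racemic because sulfur is excised in step 12.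

**Route**

Step 1
Reactants: 1 3-hydroxy-4,5-dimethoxybenzaldehyde
Product: 2 3-(benzyloxy)-4,5-dimethoxybenzaldehyde
Conditions: BnBr, K2CO3, DMF, rt
Reagents that add atoms: benzyl bromide, BrCc1ccccc1
Why: Williamson etherification of the phenoxide should be clean, and the benzyl ether is the only protecting group the B ring needs until the final hydrogenolysis.

Step 2
Reactants: 2 3-(benzyloxy)-4,5-dimethoxybenzaldehyde
Product: 4 2-[3-(benzyloxy)-4,5-dimethoxyphenyl]acetonitrile, via N-(1-tosylvinyl)formamide 3 (not isolated)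
Conditions: TosMIC, t-BuOK, DME, −40 °C; then MeOH, reflux
Reagents that add atoms: p-toluenesulfonylmethyl isocyanide (TosMIC), Cc1ccc(cc1)S(=O)(=O)C[N+]#[C-]
Why: In the van Leusen reductive cyanation the TosMIC anion adds to the aldehyde, the oxazoline opens to the N-(1-tosylvinyl)formamide, and methanolysis removes the formyl group with loss of sulfinate to give the one-carbon-homologated nitrile.

Step 3
Reactants: 4 2-[3-(benzyloxy)-4,5-dimethoxyphenyl]acetonitrile
Product: 5 2-[3-(benzyloxy)-4,5-dimethoxyphenyl]acetic acid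
Conditions: KOH, EtOH/H2O, reflux; then aq. HCl
Reagents that add atoms: potassium hydroxide, [K+].[OH-]; water, O
Why: Alkaline nitrile hydrolysis should give the arylacetic acid, since aryl methyl and benzyl ethers are inert to hydroxide.

Step 4
Reactants: 5 2-[3-(benzyloxy)-4,5-dimethoxyphenyl]acetic acid; 6 (S)-4-benzyl-2-oxazolidinone
Product: 8 (S)-4-benzyl-3-{2-[3-(benzyloxy)-4,5-dimethoxyphenyl]acetyl}oxazolidin-2-one, via mixed pivalic anhydride 7 (not isolated)
Conditions: PivCl, Et3N, THF, −20 → 0 °C; then LiCl, 6, rt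
Reagents that add atoms: none
Why: N-acylation of the oxazolidinone through the mixed pivalic anhydride (LiCl/Et3N protocol) should occur at the unhindered arylacetyl carbonyl.

Step 5
Reactants: 8 (S)-4-benzyl-3-{2-[3-(benzyloxy)-4,5-dimethoxyphenyl]acetyl}oxazolidin-2-one
Product: 9 (S)-4-benzyl-3-{(R)-2-[3-(benzyloxy)-4,5-dimethoxyphenyl]-3-hydroxypropanoyl}oxazolidin-2-one
Conditions: TiCl4, i-Pr2NEt, CH2Cl2, 0 °C; then s-trioxane, TiCl4, 0 °C; aq. NH4Cl
Reagents that add atoms: 1,3,5-trioxane, C1OCOCO1
Why: In the Evans hydroxymethylation (aldol-type addition to TiCl4-activated formaldehyde) the chelated Z-chlorotitanium enolate is attacked on the face opposite the auxiliary's benzyl group, which sets C3 as R (CH2OH ranks above aryl), and the enolate should outcompete the electron-rich arene for the electrophile.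

Step 6
Reactants: 9 (S)-4-benzyl-3-{(R)-2-[3-(benzyloxy)-4,5-dimethoxyphenyl]-3-hydroxypropanoyl}oxazolidin-2-one
Product: 10 (R)-2-[3-(benzyloxy)-4,5-dimethoxyphenyl]-3-hydroxy-N-methoxy-N-methylpropanamide
Conditions: MeNH(OMe)·HCl, AlMe3, CH2Cl2, −15 → 0 °C; cold 1 M HCl work-up
Reagents that add atoms: N,O-dimethylhydroxylamine hydrochloride, CNOC.Cl
Why: Weinreb aminolysis by the aluminium amide, directed by the free β-hydroxyl through its aluminium alkoxide, cleaves the exocyclic imide carbonyl without base, so C3 should be retained.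

Step 7
Reactants: 10 (R)-2-[3-(benzyloxy)-4,5-dimethoxyphenyl]-3-hydroxy-N-methoxy-N-methylpropanamide; 11 methyl phenyl sulfoxide
Product: 12 (3R)-3-[3-(benzyloxy)-4,5-dimethoxyphenyl]-4-hydroxy-1-(phenylsulfinyl)butan-2-one (both sulfur epimers)
Conditions: 11 (3.5 equiv), LDA (3.3 equiv), THF, −78 °C; then 10, −78 °C; AcOH quench at −78 °C
Reagents that add atoms: none
Why: In this acylation of a lithiated sulfoxide by a Weinreb amide (β-ketosulfoxide synthesis) the first equivalent of carbanion turns the hydroxyl into a lithium alkoxide, which disfavours deprotonation or β-elimination at C3, and the chelated tetrahedral adduct releases the ketone only on cold acidic quench.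

Step 8
Reactants: 12 (3R)-3-[3-(benzyloxy)-4,5-dimethoxyphenyl]-4-hydroxy-1-(phenylsulfinyl)butan-2-one
Product: 14 (3R)-3-[3-(benzyloxy)-4,5-dimethoxyphenyl]-5-(phenylsulfinyl)-2,3-dihydro-4H-pyran-4-one (both sulfur epimers), via enaminone 13 (not isolated)
Conditions: Me2NCH(OMe)2, CH2Cl2, 0 °C → rt; then AcOH, 40 °C
Reagents that add atoms: N,N-dimethylformamide dimethyl acetal, COC(OC)N(C)C
Why: Aminomethylenation of the doubly activated methylene is followed by acid-assisted 6-endo-trig addition–elimination of the primary hydroxyl on the enaminone (as in enaminone-to-chromone closure), which forms ring C while the base present is consumed at the more acidic CH2 and not at C3–H.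

Step 9
Reactants: 15 methyl methoxyacetate
Product: 16 methyl 2-methoxy-3-oxobutanoate
Conditions: LDA, THF, −78 °C; then MeC(O)N(OMe)Me, −78 → −30 °C; AcOH quench
Reagents that add atoms: N-methoxy-N-methylacetamide, CC(=O)N(C)OC
Why: Crossed Claisen-type C-acylation of the lithium ester enolate by a Weinreb amide should stop at the stable tetrahedral adduct, which prevents over-addition and proton transfer to the product.

Step 10
Reactants: 16 methyl 2-methoxy-3-oxobutanoate
Product: 17 methyl 2-methoxy-3-(trimethylsilyloxy)but-2-enoate (E/Z mixture)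
Conditions: Me3SiCl, Et3N, toluene, rt
Reagents that add atoms: chlorotrimethylsilane, C[Si](C)(C)Cl
Why: O-silylation of the ketone enol of a β-keto ester with Me3SiCl/Et3N is the standard first stage of Chan-type diene preparation.

Step 11
Reactants: 17 methyl 2-methoxy-3-(trimethylsilyloxy)but-2-enoate
Product: 18 1,2-dimethoxy-1,3-bis(trimethylsilyloxy)buta-1,3-diene (geometry inconsequential)
Conditions: LDA, THF, −78 °C; then Me3SiCl, −78 → 0 °C; hexane, filtration under argon, used crude
Reagents that add atoms: chlorotrimethylsilane, C[Si](C)(C)Cl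
Why: γ-Deprotonation of the silyl enol ether and O-silylation of the resulting ester dienolate is the established route to 1,3-bis(silyloxy)butadienes.

Step 12
Reactants: 14 (3R)-3-[3-(benzyloxy)-4,5-dimethoxyphenyl]-5-(phenylsulfinyl)-2,3-dihydro-4H-pyran-4-one; 18 1,2-dimethoxy-1,3-bis(trimethylsilyloxy)buta-1,3-diene
Product: 21 (3R)-3-[3-(benzyloxy)-4,5-dimethoxyphenyl]-5,7-dihydroxy-6-methoxychroman-4-one, via cis-fused cycloadduct 19 (not isolated), via 5,8-dihydrochromenone 20 (not isolated)
Conditions: 18 (3 equiv), toluene, 0 °C → rt, then 70 °C; then 1 M HCl, THF, 0 °C → rt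
Reagents that add atoms: none
Why: Proposed new method: the electron-rich diene 18 should add across the enone double bond of 14, which is polarised by the C4 ketone and the sulfinyl group, with its CH2 terminus bonding to the oxygen-bearing β-carbon (C8–C8a) and its ketene-acetal carbon to the sulfinyl-bearing α-carbon (C4a–C5); the closest known reaction type is the Brassard/Chan-diene cycloaddition–aromatisation on halo- and sulfinyl-activated quinones and on 3-substituted chromones. Ring A closes in a [4+2] mode, either as an asynchronous Diels–Alder reaction or, in the stepwise limit, as a Mukaiyama–Michael addition followed by 6-(enolexo)-exo-trig attack of the C4a silyl enol ether on the C5 oxocarbenium ion. Because addition is suprafacial on the ring alkene, the sulfinyl group at C4a and the hydrogen at C8a are syn in 19, and since C5 carries no hydrogen, thermal syn-elimination of benzenesulfenic acid can only restore the C4a=C8a bond to give 20. Acid then removes methanol from the C5 mixed ketal and cleaves both silyl ethers, which aromatises ring A directly to the 5-OH/6-OMe/7-OH pattern without any phenol differentiation. No new stereocentre survives, since the centres formed at C4a, C5 and C8a and the sulfur centre are all destroyed, so facial selectivity and the sulfur epimer ratio are irrelevant. The step needs regioselectivity, secured by pairing the most nucleophilic diene terminus with the β-alkoxy-enone carbon, and needs sulfoxide elimination to precede opening of O1–C8a, secured by the quaternary C4a that cannot enolise while sulfur is attached; the base-free medium leaves C3 (R) untouched, and the excess diene scavenges the sulfenic acid.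

Step 13
Reactants: 21 (3R)-3-[3-(benzyloxy)-4,5-dimethoxyphenyl]-5,7-dihydroxy-6-methoxychroman-4-one
Product: 22 (3R)-5,7-dihydroxy-3-(3-hydroxy-4,5-dimethoxyphenyl)-6-methoxychroman-4-one
Conditions: H2 (1 atm), 10% Pd/C, EtOAc, rt
Reagents that add atoms: none
Why: Neutral heterogeneous hydrogenolysis of the single aryl benzyl ether should leave the hydrogen-bonded aryl ketone and the base-labile C3 centre unchanged.

**Compound list**

1 | 3-hydroxy-4,5-dimethoxybenzaldehyde | COc1cc(C=O)cc(O)c1OC | starting material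
2 | 3-(benzyloxy)-4,5-dimethoxybenzaldehyde | COc1cc(C=O)cc(OCc2ccccc2)c1OC | intermediate
3 | N-{2-[3-(benzyloxy)-4,5-dimethoxyphenyl]-1-[(4-methylphenyl)sulfonyl]ethenyl}formamide (geometry undefined) | COc1cc(C=C(NC=O)S(=O)(=O)c2ccc(C)cc2)cc(OCc2ccccc2)c1OC | intermediate (not isolated)
4 | 2-[3-(benzyloxy)-4,5-dimethoxyphenyl]acetonitrile | COc1cc(CC#N)cc(OCc2ccccc2)c1OC | intermediate
5 | 2-[3-(benzyloxy)-4,5-dimethoxyphenyl]acetic acid | COc1cc(CC(=O)O)cc(OCc2ccccc2)c1OC | intermediate
6 | (S)-4-benzyl-2-oxazolidinone | O=C1OC[C@H](Cc2ccccc2)N1 | starting material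
7 | 2-[3-(benzyloxy)-4,5-dimethoxyphenyl]acetic pivalic anhydride | COc1cc(CC(=O)OC(=O)C(C)(C)C)cc(OCc2ccccc2)c1OC | intermediate (not isolated)
8 | (S)-4-benzyl-3-{2-[3-(benzyloxy)-4,5-dimethoxyphenyl]acetyl}oxazolidin-2-one | COc1cc(CC(=O)N2C(=O)OC[C@@H]2Cc2ccccc2)cc(OCc2ccccc2)c1OC | intermediate
9 | (S)-4-benzyl-3-{(R)-2-[3-(benzyloxy)-4,5-dimethoxyphenyl]-3-hydroxypropanoyl}oxazolidin-2-one | COc1cc([C@H](CO)C(=O)N2C(=O)OC[C@@H]2Cc2ccccc2)cc(OCc2ccccc2)c1OC | intermediate
10 | (R)-2-[3-(benzyloxy)-4,5-dimethoxyphenyl]-3-hydroxy-N-methoxy-N-methylpropanamide | COc1cc([C@H](CO)C(=O)N(C)OC)cc(OCc2ccccc2)c1OC | intermediate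
11 | methyl phenyl sulfoxide (racemic) | CS(=O)c1ccccc1 | starting material
12 | (3R)-3-[3-(benzyloxy)-4,5-dimethoxyphenyl]-4-hydroxy-1-(phenylsulfinyl)butan-2-one (both sulfur epimers) | COc1cc([C@H](CO)C(=O)CS(=O)c2ccccc2)cc(OCc2ccccc2)c1OC | intermediate
13 | (4R)-4-[3-(benzyloxy)-4,5-dimethoxyphenyl]-1-(dimethylamino)-5-hydroxy-2-(phenylsulfinyl)pent-1-en-3-one | COc1cc([C@H](CO)C(=O)C(=CN(C)C)S(=O)c2ccccc2)cc(OCc2ccccc2)c1OC | intermediate (not isolated)
14 | (3R)-3-[3-(benzyloxy)-4,5-dimethoxyphenyl]-5-(phenylsulfinyl)-2,3-dihydro-4H-pyran-4-one (both sulfur epimers) | COc1cc([C@@H]2COC=C(S(=O)c3ccccc3)C2=O)cc(OCc2ccccc2)c1OC | intermediate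
15 | methyl methoxyacetate | COCC(=O)OC | starting material
16 | methyl 2-methoxy-3-oxobutanoate | COC(C(C)=O)C(=O)OC | intermediate
17 | methyl 2-methoxy-3-(trimethylsilyloxy)but-2-enoate | COC(=O)C(OC)=C(C)O[Si](C)(C)C | intermediate
18 | 1,2-dimethoxy-1,3-bis(trimethylsilyloxy)buta-1,3-diene | C=C(O[Si](C)(C)C)C(OC)=C(OC)O[Si](C)(C)C | intermediate
19 | (3R)-3-[3-(benzyloxy)-4,5-dimethoxyphenyl]-5,6-dimethoxy-4a-(phenylsulfinyl)-5,7-bis(trimethylsilyloxy)-2,3,4a,5,8,8a-hexahydro-4H-chromen-4-one (cis ring fusion; C4a, C5, C8a and S undefined) | COc1cc([C@@H]2COC3CC(O[Si](C)(C)C)=C(OC)C(OC)(O[Si](C)(C)C)C3(S(=O)c3ccccc3)C2=O)cc(OCc2ccccc2)c1OC | intermediate (not isolated)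
20 | (3R)-3-[3-(benzyloxy)-4,5-dimethoxyphenyl]-5,6-dimethoxy-5,7-bis(trimethylsilyloxy)-2,3,5,8-tetrahydro-4H-chromen-4-one (C5 undefined) | COc1cc([C@@H]2COC3=C(C2=O)C(OC)(O[Si](C)(C)C)C(OC)=C(O[Si](C)(C)C)C3)cc(OCc2ccccc2)c1OC | intermediate (not isolated)
21 | (3R)-3-[3-(benzyloxy)-4,5-dimethoxyphenyl]-5,7-dihydroxy-6-methoxychroman-4-one | COc1cc([C@@H]2COc3cc(O)c(OC)c(O)c3C2=O)cc(OCc2ccccc2)c1OC | intermediate
22 | (3R)-5,7-dihydroxy-3-(3-hydroxy-4,5-dimethoxyphenyl)-6-methoxychroman-4-one | COc1cc([C@@H]2COc3cc(O)c(OC)c(O)c3C2=O)cc(O)c1OC | target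

**Step count and risks**

Total step count: 13. Longest linear sequence: 10 steps (steps 1–8, 12, 13); the diene arm (steps 9–11) joins at step 12.

Most likely to fail, step 12 (Proposed new method): the diene may be consumed by protodesilylation, or add only in the Michael sense with subsequent opening of ring C at O1–C8a, or the push–pull enone may react too slowly below the temperature at which the diene decomposes, so that ring A does not close. The fallback uses known chemistry, sets out from 9 and rejoins the route at 22, bringing ring A in preformed as a C2-symmetric phenol so that ring closure is regiochemically unambiguous. Benzylation of commercial 3,5-dihydroxy-4-methoxybenzaldehyde (BnBr, K2CO3, DMF) would give 3,5-bis(benzyloxy)-4-methoxybenzaldehyde F1. Baeyer–Villiger oxidation and formate hydrolysis (mCPBA, CH2Cl2; then NaOH, MeOH) would give 3,5-bis(benzyloxy)-4-methoxyphenol F2. Mitsunobu etherification of the primary alcohol of 9 with F2 (PPh3, DIAD, toluene, 0 °C) would give the aryl ether (S)-4-benzyl-3-{(R)-2-[3-(benzyloxy)-4,5-dimethoxyphenyl]-3-[3,5-bis(benzyloxy)-4-methoxyphenoxy]propanoyl}oxazolidin-2-one F3. Removal of the auxiliary (LiOH, H2O2, THF/H2O, 0 °C) would give (R)-2-[3-(benzyloxy)-4,5-dimethoxyphenyl]-3-[3,5-bis(benzyloxy)-4-methoxyphenoxy]propanoic acid F4. Intramolecular Friedel–Crafts acylation (TFAA, CH2Cl2, 0 °C) at either of the two equivalent ortho positions would close ring C to (3R)-5,7-bis(benzyloxy)-3-[3-(benzyloxy)-4,5-dimethoxyphenyl]-6-methoxychroman-4-one F5. Hydrogenolysis of all three benzyl ethers (H2, Pd/C, EtOAc) would then give 22.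

Second, step 7: deprotonation at the benzylic C3–H by the strongly basic lithiated sulfoxide may compete with carbonyl addition, eroding the C3 configuration or triggering retro-aldol loss of formaldehyde. The fallback sets out from 10 and rejoins at 12, using a less basic sulfide-level Grignard reagent and oxidising sulfur afterwards. Addition of (phenylthio)methylmagnesium chloride (from chloromethyl phenyl sulfide and Mg; THF, 0 °C) would give (3R)-3-[3-(benzyloxy)-4,5-dimethoxyphenyl]-4-hydroxy-1-(phenylthio)butan-2-one F6, and NaIO4 (MeOH/H2O, 0 °C) would oxidise the sulfide to sulfoxide 12.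

Third, step 8: the free β-hydroxy ketone may dehydrate by E1cB or epimerise at C3 under the amine liberated during aminomethylenation, or the enaminone may resist O-cyclisation. The fallback sets out from 10 and rejoins at 14, making ring C before sulfur is introduced and without amine base. Ethynylmagnesium bromide (THF, 0 °C) would give the ynone (4R)-4-[3-(benzyloxy)-4,5-dimethoxyphenyl]-5-hydroxypent-1-yn-3-one F7. Silver-catalysed 6-endo-dig cyclisation (AgOTf, CH2Cl2, rt) would give (3R)-3-[3-(benzyloxy)-4,5-dimethoxyphenyl]-2,3-dihydro-4H-pyran-4-one F8. Electrophilic sulfenylation at the nucleophilic α-carbon of the vinylogous ester (PhSCl, CH2Cl2, −78 °C; then pyridine) would give (3R)-3-[3-(benzyloxy)-4,5-dimethoxyphenyl]-5-(phenylthio)-2,3-dihydro-4H-pyran-4-one F9. mCPBA (1 equiv, CH2Cl2, −78 °C) would then give sulfoxide 14.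

**Further compounds**

F1 | step 12 | 3,5-bis(benzyloxy)-4-methoxybenzaldehyde | COc1c(OCc2ccccc2)cc(C=O)cc1OCc1ccccc1
F2 | step 12 | 3,5-bis(benzyloxy)-4-methoxyphenol | COc1c(OCc2ccccc2)cc(O)cc1OCc1ccccc1
F3 | step 12 | (S)-4-benzyl-3-{(R)-2-[3-(benzyloxy)-4,5-dimethoxyphenyl]-3-[3,5-bis(benzyloxy)-4-methoxyphenoxy]propanoyl}oxazolidin-2-one | COc1cc([C@H](COc2cc(OCc3ccccc3)c(OC)c(OCc3ccccc3)c2)C(=O)N2C(=O)OC[C@@H]2Cc2ccccc2)cc(OCc2ccccc2)c1OC
F4 | step 12 | (R)-2-[3-(benzyloxy)-4,5-dimethoxyphenyl]-3-[3,5-bis(benzyloxy)-4-methoxyphenoxy]propanoic acid | COc1cc([C@H](COc2cc(OCc3ccccc3)c(OC)c(OCc3ccccc3)c2)C(=O)O)cc(OCc2ccccc2)c1OC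
F5 | step 12 | (3R)-5,7-bis(benzyloxy)-3-[3-(benzyloxy)-4,5-dimethoxyphenyl]-6-methoxychroman-4-one | COc1cc([C@@H]2COc3cc(OCc4ccccc4)c(OC)c(OCc4ccccc4)c3C2=O)cc(OCc2ccccc2)c1OC
F6 | step 7 | (3R)-3-[3-(benzyloxy)-4,5-dimethoxyphenyl]-4-hydroxy-1-(phenylthio)butan-2-one | COc1cc([C@H](CO)C(=O)CSc2ccccc2)cc(OCc2ccccc2)c1OC
F7 | step 8 | (4R)-4-[3-(benzyloxy)-4,5-dimethoxyphenyl]-5-hydroxypent-1-yn-3-one | COc1cc([C@H](CO)C(=O)C#C)cc(OCc2ccccc2)c1OC
F8 | step 8 | (3R)-3-[3-(benzyloxy)-4,5-dimethoxyphenyl]-2,3-dihydro-4H-pyran-4-one | COc1cc([C@@H]2COC=CC2=O)cc(OCc2ccccc2)c1OC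
F9 | step 8 | (3R)-3-[3-(benzyloxy)-4,5-dimethoxyphenyl]-5-(phenylthio)-2,3-dihydro-4H-pyran-4-one | COc1cc([C@@H]2COC=C(Sc3ccccc3)C2=O)cc(OCc2ccccc2)c1OC
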